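## Retrosynthetic overview

1. Endgame: the hydroquinone is unveiled from its dimethyl ether (oxidation to the quinone, then reduction), the C3 PMB ether falls in the same operation, and the C5' acetate comes from acylation of the carbinol.
2. Aryl–C1'–C2' bond and the (E)-C2'=C3'(CH3) olefin: zirconium-catalysed methylalumination of a terminal alkyne, then palladium-catalysed coupling of the alkenylalane with a benzylic chloride. The C5' carbinol comes from catalyst-controlled propargylation of a geranial-type enal.
3. Oxolane: the C3 carbinol comes from the C3 ketone (CBS reduction). The C4–C5 bond is closed by an enantioselective [1,3] O-to-C (Petasis–Ferrier) rearrangement of a 4-methylene-1,3-dioxolane, assembled from the terminal (E)-enal of doubly oxidised geraniol (its CHO carbon becomes C5), 2-hydroxyisobutyric acid and one CH2 (titanium methylenation).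
4. Enabling feature: in the oxolane (O1, C2, C3, C4, C5) the C3 oxygen and O1 are 1,3-related across the quaternary C2(CH3)2, with C4H2 between C3 and C5. C5 is an aldehyde-level, allylic carbon that both oxygens can hold as an acetal, so C4–C5 is the aldol bond between the enol carbon of a C3 ketone and the O1-stabilised cation at C5. The quaternary C2 leaves C4 as the only enolisable position.
5. Ring order: 1,3-dioxolan-4-one (temporary), then 4-methylene-1,3-dioxolane (temporary), then the oxolane (the only ring built). The benzene ring is bought as 4-methoxy-2-methylphenol.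

Key step: step 5

Remark (assumption): the sense of induction of the chiral phosphoric acid in step 10 is assigned by analogy with related allylboration models. Both antipodes are available, and in steps 5 and 10 the one that gives the drawn configuration is meant. Labels used in the text: oxolane O1, C2 (CMe2), C3 (carbinol), C4 (CH2), C5 (allylic CH); side chain C1' (benzylic) to C11' (bonded to C5).

## Route

Step 1
Reactants: 1 geraniol
Product: 2 geranyl tert-butyldiphenylsilyl ether
Conditions: TBDPSCl, imidazole, DMF, 0 °C → rt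
Reagents that add atoms: tert-butyl(chloro)diphenylsilane, CC(C)(C)[Si](Cl)(c1ccccc1)c1ccccc1
Why: Imidazole-promoted silylation of the primary allylic alcohol gives an ether that, unlike an ester, survives the later titanium methylenation.

Step 2
Reactants: 2 geranyl tert-butyldiphenylsilyl ether
Product: 4 (2E,6E)-8-(tert-butyldiphenylsilyloxy)-2,6-dimethylocta-2,6-dienal, via the allylic alcohol 3 (not isolated)
Conditions: SeO2 (cat.), tBuOOH, salicylic acid (cat.), CH2Cl2, rt; then crude material, MnO2, CH2Cl2, rt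
Reagents that add atoms: selenium dioxide, O=[Se]=O; tert-butyl hydroperoxide (terminal oxidant), CC(C)(C)OO
Why: The catalytic SeO2/tBuOOH allylic oxidation (ene reaction, then [2,3] shift) attacks the (E)-methyl of the more electron-rich terminal alkene, and MnO2 then converges the alcohol/aldehyde mixture on the (E)-enal.

Step 3
Reactants: 4 the (E)-enal; 5 2-hydroxyisobutyric acid
Product: 6 rac-2-[(2E,6E)-8-(tert-butyldiphenylsilyloxy)-6-methylocta-2,6-dien-2-yl]-5,5-dimethyl-1,3-dioxolan-4-one
Conditions: TsOH·H2O (cat.), pentane, reflux, Dean–Stark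
Reagents that add atoms: 2-hydroxyisobutyric acid (5), CC(C)(O)C(=O)O
Why: Acid-catalysed acetalisation of an aldehyde with an α-hydroxy acid to a 1,3-dioxolan-4-one is driven by azeotropic removal of water at low temperature; the acetal centre forms racemic and is erased in step 5.

Step 4
Reactants: 6 the dioxolanone
Product: 7 rac-2-[(2E,6E)-8-(tert-butyldiphenylsilyloxy)-6-methylocta-2,6-dien-2-yl]-4,4-dimethyl-5-methylidene-1,3-dioxolane
Conditions: Cp2TiMe2, PhMe, 65 °C, dark; filtration through basic alumina
Reagents that add atoms: dimethyltitanocene, C[Ti](C)(C1C=CC=C1)C1C=CC=C1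
Why: Petasis methylenation of the lactone-type carbonyl (via Cp2Ti=CH2 and an oxatitanacyclobutane) runs under non-acidic conditions that keep the enol acetal intact; the silyl ether and the alkenes are inert.

Step 5
Reactants: 7 the 4-methylene-1,3-dioxolane
Product: 8 (5S)-5-[(2E,6E)-8-(tert-butyldiphenylsilyloxy)-6-methylocta-2,6-dien-2-yl]-2,2-dimethyloxolan-3-one
Conditions: TRIP [3,3'-bis(2,4,6-triisopropylphenyl)-1,1'-binaphthyl-2,2'-diyl hydrogen phosphate] (10 mol%, antipode giving 5S), 4 Å MS, PhMe, −40 → 0 °C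
Reagents that add atoms: none
Why: Proposed new method: the chiral phosphoric acid hydrogen-bonds to and protonates the enol-ether oxygen of 7, the acetal C–O bond on that side ionises (the leaving group is an enol, the cation a 2-alkenyl oxocarbenium ion stabilised by O1 and the adjacent C=C), and the enol CH2 then attacks the oxocarbenium carbon inside the hydrogen-bonded chiral ion pair, a net [1,3] O-to-C shift that forms the C4–C5 bond and closes the oxolane before tautomerisation to the ketone. The closest known reaction types are the aluminium-promoted Petasis–Ferrier rearrangement of 4-methylene-1,3-dioxolanes to oxolan-3-ones (same bond, same ring, no absolute control) and chiral phosphoric acid-catalysed Petasis–Ferrier-type rearrangements of vinyl acetals and hemiaminal vinyl ethers; the enantioselective version on this dioxolane class is what is new. The ring closes in a formally 5-(enolendo)-endo-trig mode, the closure already established for the aluminium-promoted reaction. C5 is the only new stereocentre and is set by the catalyst: the phosphate anion binds the enol OH and covers one face of the planar (E)-oxocarbenium ion, and the antipode that gives (5S) has to be fixed in the first runs. The step needs attack at the oxocarbenium carbon and not at its vinylogous terminus (a formal [3,3] shift to an oxepanone), which the five-membered transition state and the gem-dimethyl group at C2 favour, and it needs the enol ether to stay exocyclic, which the quaternary C2 guarantees because reversible C-protonation can only return the same CH2 enol ether. Dry conditions suppress acetal hydrolysis, and the silyl ether and trisubstituted alkenes should be inert to the weak acid.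

Step 6
Reactants: 8 the (5S)-ketone
Product: 9 (3S,5S)-5-[(2E,6E)-8-(tert-butyldiphenylsilyloxy)-6-methylocta-2,6-dien-2-yl]-2,2-dimethyloxolan-3-ol (3-OH cis to the C5 side chain)
Conditions: (R)-Me-CBS [(3aR)-1-methyl-3,3-diphenyltetrahydro-1H,3H-pyrrolo[1,2-c][1,3,2]oxazaborole] (20 mol%), catecholborane, PhMe, −78 °C
Reagents that add atoms: none
Why: In this Corey–Bakshi–Shibata reduction the quaternary C2 is the large and C4H2 the small group, so the (R)-catalyst should deliver hydride to give (3S); approach anti to the C5 side chain reinforces the cis isomer, and catecholborane does not hydroborate the trisubstituted alkenes at this temperature.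

Step 7
Reactants: 9 the cis-alcohol
Product: 10 (3S,5S)-5-[(2E,6E)-8-(tert-butyldiphenylsilyloxy)-6-methylocta-2,6-dien-2-yl]-3-[(4-methoxybenzyl)oxy]-2,2-dimethyloxolane
Conditions: NaH, PMBCl, Bu4NI (cat.), DMF, 0 °C → rt
Reagents that add atoms: 4-methoxybenzyl chloride, COc1ccc(CCl)cc1
Why: Williamson etherification of the hindered secondary alkoxide (iodide catalysis) installs a group that withstands fluoride, AlMe3 and acylation and leaves oxidatively in the last step.

Step 8
Reactants: 10 the PMB ether
Product: 11 (3S,5S)-5-[(2E,6E)-8-hydroxy-6-methylocta-2,6-dien-2-yl]-3-[(4-methoxybenzyl)oxy]-2,2-dimethyloxolane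
Conditions: TBAF, THF, 0 °C → rt
Reagents that add atoms: none
Why: Fluoride-mediated desilylation frees the primary allylic alcohol while the PMB ether and the oxolane are untouched.

Step 9
Reactants: 11 the primary allylic alcohol
Product: 12 (3S,5S)-5-[(2E,6E)-6-methyl-8-oxoocta-2,6-dien-2-yl]-3-[(4-methoxybenzyl)oxy]-2,2-dimethyloxolane
Conditions: MnO2, CH2Cl2, rt
Reagents that add atoms: none
Why: MnO2 oxidises only the allylic alcohol and keeps the (E)-geometry of the resulting geranial-type enal.

Step 10
Reactants: 12 the geranial-type enal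
Product: 13 (3S,5S)-5-[(2E,6E,8S)-8-hydroxy-6-methylundeca-2,6-dien-10-yn-2-yl]-3-[(4-methoxybenzyl)oxy]-2,2-dimethyloxolane
Conditions: allenylboronic acid pinacol ester, (S)-TRIP [(S)-3,3'-bis(2,4,6-triisopropylphenyl)-1,1'-binaphthyl-2,2'-diyl hydrogen phosphate] (10 mol%), 4 Å MS, PhMe, 0 °C
Reagents that add atoms: allenylboronic acid pinacol ester, C=C=CB1OC(C)(C)C(C)(C)O1
Why: Chiral phosphoric acid-catalysed allenylboration (SE2' propargylation through a six-membered transition state in which the acid binds the boronate oxygen and the formyl hydrogen) sets the C5' carbinol under catalyst control, independent of the remote oxolane.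

Step 11
Reactants: 14 4-methoxy-2-methylphenol
Product: 15 2-hydroxy-5-methoxy-3-methylbenzaldehyde
Conditions: MgCl2, Et3N, (CH2O)n, MeCN, reflux
Reagents that add atoms: paraformaldehyde (formaldehyde), C=O
Why: The magnesium phenoxide-directed ortho-formylation (Casnati–Skattebøl) can only go to the single free ortho position, which fixes the 2,6-dialkyl pattern of the hydroquinone.

Step 12
Reactants: 15 the salicylaldehyde
Product: 16 2,5-dimethoxy-3-methylbenzaldehyde
Conditions: MeI, K2CO3, DMF, rt
Reagents that add atoms: iodomethane, CI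
Why: Williamson O-methylation of the phenol gives the robust dimethyl ether form of the hydroquinone.

Step 13
Reactants: 16 the dimethoxy aldehyde
Product: 17 (2,5-dimethoxy-3-methylphenyl)methanol
Conditions: NaBH4, MeOH, 0 °C
Reagents that add atoms: none
Why: Borohydride reduction of the aryl aldehyde gives the benzylic alcohol.

Step 14
Reactants: 17 the benzylic alcohol
Product: 18 1-(chloromethyl)-2,5-dimethoxy-3-methylbenzene
Conditions: SOCl2, CH2Cl2, 0 °C; used crude
Reagents that add atoms: thionyl chloride, O=S(Cl)Cl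
Why: Chlorination through the chlorosulfite is fast for this electron-rich benzylic alcohol and gives the electrophile for the cross-coupling.

Step 15
Reactants: 13 the homopropargylic alcohol; 18 the benzylic chloride
Product: 20 (3S,5S)-5-[(2E,6E,8S,10E)-12-(2,5-dimethoxy-3-methylphenyl)-8-hydroxy-6,10-dimethyldodeca-2,6,10-trien-2-yl]-3-[(4-methoxybenzyl)oxy]-2,2-dimethyloxolane, via the (E)-alkenylalane 19 (not isolated)
Conditions: AlMe3 (3.5 equiv), Cp2ZrCl2 (0.25 equiv), CH2Cl2, 0 °C → rt; volatiles removed; then 18, Pd(PPh3)4 (5 mol%), THF, rt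
Reagents that add atoms: trimethylaluminium, C[Al](C)C; benzylic chloride 18, COc1cc(C)c(OC)c(CCl)c1
Why: Negishi zirconium-catalysed methylalumination (syn addition, methyl to the internal carbon, the hydroxyl carried as its aluminium alkoxide) gives the (E)-alkenylalane, and palladium-catalysed cross-coupling with the benzylic chloride then forms the aryl–C1'–C2' connection with retention of the olefin geometry.

Step 16
Reactants: 20 the C5' alcohol
Product: 21 the C5' acetate of 20, (3S,5S)-5-[(2E,6E,8S,10E)-8-acetoxy-12-(2,5-dimethoxy-3-methylphenyl)-6,10-dimethyldodeca-2,6,10-trien-2-yl]-3-[(4-methoxybenzyl)oxy]-2,2-dimethyloxolane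
Conditions: Ac2O, pyridine, DMAP (cat.), CH2Cl2, 0 °C → rt
Reagents that add atoms: acetic anhydride, CC(=O)OC(C)=O
Why: DMAP-catalysed acylation of the only free hydroxyl installs the allylic acetate without touching the stereocentre.

Step 17
Reactants: 21 the acetate
Product: 23 CNP0227918.2, 2-[(2E,5S,6E,10E)-5-acetoxy-11-[(2S,4S)-4-hydroxy-5,5-dimethyloxolan-2-yl]-3,7-dimethyldodeca-2,6,10-trien-1-yl]-6-methylbenzene-1,4-diol, via the quinone 22 (not isolated)
Conditions: (NH4)2Ce(NO3)6 (5 equiv), MeCN/H2O (4:1), 0 °C; then aq. Na2S2O4, EtOAc, rt, under argon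
Reagents that add atoms: water, O
Why: Ceric ammonium nitrate oxidatively demethylates the 1,4-dimethoxyarene to the p-quinone and cleaves the PMB ether in the same pot, and dithionite then reduces the quinone to the hydroquinone; the acetate, the free carbinol and the trisubstituted alkenes should tolerate this short, cold sequence.

## Compound list

1 | geraniol, (2E)-3,7-dimethylocta-2,6-dien-1-ol | CC(C)=CCC/C(C)=C/CO | starting material
2 | geranyl tert-butyldiphenylsilyl ether | CC(C)=CCC/C(C)=C/CO[Si](c1ccccc1)(c1ccccc1)C(C)(C)C | intermediate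
3 | (2E,6E)-8-(tert-butyldiphenylsilyloxy)-2,6-dimethylocta-2,6-dien-1-ol | OC/C(C)=C/CC/C(C)=C/CO[Si](c1ccccc1)(c1ccccc1)C(C)(C)C | intermediate
4 | (2E,6E)-8-(tert-butyldiphenylsilyloxy)-2,6-dimethylocta-2,6-dienal | O=C/C(C)=C/CC/C(C)=C/CO[Si](c1ccccc1)(c1ccccc1)C(C)(C)C | intermediate
5 | 2-hydroxyisobutyric acid (2-hydroxy-2-methylpropanoic acid) | CC(C)(O)C(=O)O | starting material
6 | rac-2-[(2E,6E)-8-(tert-butyldiphenylsilyloxy)-6-methylocta-2,6-dien-2-yl]-5,5-dimethyl-1,3-dioxolan-4-one | CC1(C)OC(/C(C)=C/CC/C(C)=C/CO[Si](c2ccccc2)(c2ccccc2)C(C)(C)C)OC1=O | intermediate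
7 | rac-2-[(2E,6E)-8-(tert-butyldiphenylsilyloxy)-6-methylocta-2,6-dien-2-yl]-4,4-dimethyl-5-methylidene-1,3-dioxolane | C=C1OC(/C(C)=C/CC/C(C)=C/CO[Si](c2ccccc2)(c2ccccc2)C(C)(C)C)OC1(C)C | intermediate
8 | (5S)-5-[(2E,6E)-8-(tert-butyldiphenylsilyloxy)-6-methylocta-2,6-dien-2-yl]-2,2-dimethyloxolan-3-one | CC(C)(C)[Si](c1ccccc1)(c1ccccc1)OC/C=C(\C)CC/C=C(\C)[C@@H]1CC(=O)C(C)(C)O1 | intermediate
9 | (3S,5S)-5-[(2E,6E)-8-(tert-butyldiphenylsilyloxy)-6-methylocta-2,6-dien-2-yl]-2,2-dimethyloxolan-3-ol | CC(C)(C)[Si](c1ccccc1)(c1ccccc1)OC/C=C(\C)CC/C=C(\C)[C@@H]1C[C@H](O)C(C)(C)O1 | intermediate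
10 | (3S,5S)-5-[(2E,6E)-8-(tert-butyldiphenylsilyloxy)-6-methylocta-2,6-dien-2-yl]-3-[(4-methoxybenzyl)oxy]-2,2-dimethyloxolane | CC(C)(C)[Si](c1ccccc1)(c1ccccc1)OC/C=C(\C)CC/C=C(\C)[C@@H]1C[C@H](OCc2ccc(OC)cc2)C(C)(C)O1 | intermediate
11 | (3S,5S)-5-[(2E,6E)-8-hydroxy-6-methylocta-2,6-dien-2-yl]-3-[(4-methoxybenzyl)oxy]-2,2-dimethyloxolane | OC/C=C(\C)CC/C=C(\C)[C@@H]1C[C@H](OCc2ccc(OC)cc2)C(C)(C)O1 | intermediate
12 | (3S,5S)-5-[(2E,6E)-6-methyl-8-oxoocta-2,6-dien-2-yl]-3-[(4-methoxybenzyl)oxy]-2,2-dimethyloxolane | O=C/C=C(\C)CC/C=C(\C)[C@@H]1C[C@H](OCc2ccc(OC)cc2)C(C)(C)O1 | intermediate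
13 | (3S,5S)-5-[(2E,6E,8S)-8-hydroxy-6-methylundeca-2,6-dien-10-yn-2-yl]-3-[(4-methoxybenzyl)oxy]-2,2-dimethyloxolane | C#CC[C@H](O)/C=C(\C)CC/C=C(\C)[C@@H]1C[C@H](OCc2ccc(OC)cc2)C(C)(C)O1 | intermediate
14 | 4-methoxy-2-methylphenol | COc1ccc(O)c(C)c1 | starting material
15 | 2-hydroxy-5-methoxy-3-methylbenzaldehyde | COc1cc(C)c(O)c(C=O)c1 | intermediate
16 | 2,5-dimethoxy-3-methylbenzaldehyde | COc1cc(C)c(OC)c(C=O)c1 | intermediate
17 | (2,5-dimethoxy-3-methylphenyl)methanol | COc1cc(C)c(OC)c(CO)c1 | intermediate
18 | 1-(chloromethyl)-2,5-dimethoxy-3-methylbenzene | COc1cc(C)c(OC)c(CCl)c1 | intermediate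
19 | (E)-alkenyl(dimethyl)alane from 13 (AlMe2 on C2', methyl on C3', C5' oxygen as its dimethylaluminium alkoxide) | C[Al](C)/C=C(\C)C[C@H](O[Al](C)C)/C=C(\C)CC/C=C(\C)[C@@H]1C[C@H](OCc2ccc(OC)cc2)C(C)(C)O1 | intermediate
20 | (3S,5S)-5-[(2E,6E,8S,10E)-12-(2,5-dimethoxy-3-methylphenyl)-8-hydroxy-6,10-dimethyldodeca-2,6,10-trien-2-yl]-3-[(4-methoxybenzyl)oxy]-2,2-dimethyloxolane | COc1cc(C)c(OC)c(C/C=C(\C)C[C@H](O)/C=C(\C)CC/C=C(\C)[C@@H]2C[C@H](OCc3ccc(OC)cc3)C(C)(C)O2)c1 | intermediate
21 | (3S,5S)-5-[(2E,6E,8S,10E)-8-acetoxy-12-(2,5-dimethoxy-3-methylphenyl)-6,10-dimethyldodeca-2,6,10-trien-2-yl]-3-[(4-methoxybenzyl)oxy]-2,2-dimethyloxolane | COc1cc(C)c(OC)c(C/C=C(\C)C[C@H](OC(C)=O)/C=C(\C)CC/C=C(\C)[C@@H]2C[C@H](OCc3ccc(OC)cc3)C(C)(C)O2)c1 | intermediate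
22 | 2-[(2E,5S,6E,10E)-5-acetoxy-11-[(2S,4S)-4-hydroxy-5,5-dimethyloxolan-2-yl]-3,7-dimethyldodeca-2,6,10-trien-1-yl]-6-methyl-1,4-benzoquinone | CC(=O)O[C@H](/C=C(\C)CC/C=C(\C)[C@@H]1C[C@H](O)C(C)(C)O1)C/C(C)=C/CC1=CC(=O)C=C(C)C1=O | intermediate
23 | CNP0227918.2, 2-[(2E,5S,6E,10E)-5-acetoxy-11-[(2S,4S)-4-hydroxy-5,5-dimethyloxolan-2-yl]-3,7-dimethyldodeca-2,6,10-trien-1-yl]-6-methylbenzene-1,4-diol | CC(=O)O[C@H](/C=C(\C)CC/C=C(\C)[C@@H]1C[C@H](O)C(C)(C)O1)C/C(C)=C/Cc1cc(O)cc(C)c1O | target

## Step count and risks

Total step count: 17. Longest linear sequence: 13 steps (steps 1–10 and 15–17, from geraniol).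

Steps most likely to fail:

1. Step 5 (Proposed new method). The ion pair may discriminate the two faces of the oxocarbenium ion poorly, or the enol ether may be lost to non-productive protonation and hydrolysis. Fallback, from 7 back to 9: the rearrangement is run under the established achiral aluminium protocol (Me2AlCl, CH2Cl2, −78 °C), which should give the racemic ketone F1. The stereochemical problem then moves to the next operation: (R)-Me-CBS/catecholborane reduces both enantiomers to (3S) carbinols under reagent control. The (3S,5S)-cis alcohol 9 is separated by chromatography from the (3S,5R)-trans alcohol F2, and the route is rejoined at 9 at the cost of half of the material.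

2. Step 15. The alkoxide-bearing alane may transmetalate sluggishly or be protonated before coupling, and the Lewis-acidic medium may open the allylic oxolane during a slow coupling. Fallback, from 13 back to 20: the polarity of the coupling is reversed. After the same methylalumination the alane 19 is quenched with I2 (THF, −30 °C) to the (E)-vinyl iodide F3. Chloride 18 is converted with zinc dust and LiCl (THF) into the benzylic zinc chloride F4. A Negishi coupling of F3 with an excess of F4 (Pd(PPh3)4, THF, rt) should give 20, where the route is rejoined.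

3. Step 17. The longer exposure needed for PMB cleavage may over-oxidise the side chain or let the acidic medium ionise the allylic acetate. Fallback, from 21 back to 22: the PMB group is first removed without oxidant (MgBr2·OEt2, Me2S, CH2Cl2, rt) to give the C3 alcohol F5. A short treatment with (NH4)2Ce(NO3)6 (2.5 equiv, 0 °C) then only has to oxidise the dimethoxyarene and should give the quinone 22, where the route is rejoined (dithionite reduction to 23).

Further compounds
F1 | step 5 | rac-5-[(2E,6E)-8-(tert-butyldiphenylsilyloxy)-6-methylocta-2,6-dien-2-yl]-2,2-dimethyloxolan-3-one | CC(C)(C)[Si](c1ccccc1)(c1ccccc1)OC/C=C(\C)CC/C=C(\C)C1CC(=O)C(C)(C)O1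
F2 | step 5 | (3S,5R)-5-[(2E,6E)-8-(tert-butyldiphenylsilyloxy)-6-methylocta-2,6-dien-2-yl]-2,2-dimethyloxolan-3-ol (trans) | CC(C)(C)[Si](c1ccccc1)(c1ccccc1)OC/C=C(\C)CC/C=C(\C)[C@H]1C[C@H](O)C(C)(C)O1
F3 | step 15 | (3S,5S)-5-[(2E,6E,8S,10E)-8-hydroxy-11-iodo-6,10-dimethylundeca-2,6,10-trien-2-yl]-3-[(4-methoxybenzyl)oxy]-2,2-dimethyloxolane | I/C=C(\C)C[C@H](O)/C=C(\C)CC/C=C(\C)[C@@H]1C[C@H](OCc2ccc(OC)cc2)C(C)(C)O1
F4 | step 15 | (2,5-dimethoxy-3-methylbenzyl)zinc chloride | COc1cc(C)c(OC)c(C[Zn]Cl)c1
F5 | step 17 | (3S,5S)-5-[(2E,6E,8S,10E)-8-acetoxy-12-(2,5-dimethoxy-3-methylphenyl)-6,10-dimethyldodeca-2,6,10-trien-2-yl]-2,2-dimethyloxolan-3-ol | COc1cc(C)c(OC)c(C/C=C(\C)C[C@H](OC(C)=O)/C=C(\C)CC/C=C(\C)[C@@H]2C[C@H](O)C(C)(C)O2)c1
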